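In a one-step world, where D did nothing but decay by a single first-order step, c(D) would halve in the same time wherever I started counting, so two readings on the tail would carry me to any later hour. I therefore looked for that time in these runs, in which X gives D and G under the catalyst J.

| setting | delta | gamma | epsilon | flask |
|---|---|---|---|---|
| X | 0.74 M | 1.7 M | 1.1 M | 1.1 M |
| J | 2.2 mM | 2.2 mM | 3.3 mM | 2.2 mM |
| remark | run made earlier | run made earlier | run made earlier |  |
| time |  |  |  | 25 h |

- delta (time / h: D / %, G / %): 1.33: 13, 1; 4.00: 10, 13; 8.00: 7, 31; 10.0: 2, 31; 15.0: 3, 43; 20.0: 1, 46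
- gamma (time / h: D / %, G / %): 1.50: 18, 1; 2.50: 20, 7; 4.00: 14, 13; 8.00: 8, 29; 12.0: 6, 37; 20.0: 4, 44
- epsilon (time / h: D / %, G / %): 2.00: 17, 3; 5.00: 14, 21; 10.0: 8, 37; 15.0: 0, 42; 20.0: 6, 45

(scatter of a reading: 2 percentage points)

- the numbers in the tables scatter with a standard deviation of 2 percentage points

1. ratio of D to G at 4.0 min
2. ratio of D to G at 80 min
3. ratio of D to G at 25 h
4. which of D and G there is more of at 25 h

The delta and gamma runs share 2.2 mM of J, so I averaged them: c(D) read 12.0% at 4.00 h, 7.50% at 8.00 h and 2.50% at 20.0 h, where G read 45.0%. The later stretch gave the fade half-life, the time in which c(D) halves on the tail, an apparent first-order half-life, of 7.57 h. For a bound from above on D/G in the flask at 25 h, I stopped the fade at 20.0 h and took the lower G reading, which gave 0.0568. For a bound from below, I kept the earlier stretch's half-life of 5.90 h, shorter than the tail's, from 8.00 h onward and took the higher G reading, which gave 0.0221. Between them, the fade half-life put c(D) at 1.58% and the ratio at 0.0352, with G ahead.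

The forecast gave ratios of 200, 8 and 0.06 with G leading, reading “D is about 3% and G about 47%”, which put its last ratio just above my upper bound.

The flask gave 216, 7.33 and 0.0224, with D at 0.992% and G at 44.2%, so the last ratio stood at the low end of my bracket.

    X ⇌ D (K = 0.920, k = 0.209 /h)
    D ⇌ G (K = 25.0, k = 0.0282 /h)
    G + J ⇌ L + J, rate k3*[J]*[G] forward; the back reaction follows from the equilibrium constant (K = 0.573, k = 37.7 /M/h)
    L ⇌ X (k = 0.0201 /h)
    D → Q (k = 0.184 /h)
    X + J ⇌ Z, settled at all times (K = 0.638 /M)

In the flask, c(D) went from 3.37% at 12.5 h to 0.992% at 25.0 h, a fade half-life of 7.08 h. I carried the fade half-life of 7.57 h read from the runs unchanged to the neighbour charged with 1.9 M of X, where it again gave c(D) 1.58% and a ratio of 0.0352 at 25 h. That neighbour held D at 0.996% and G at 44.2%, a ratio of 0.0226.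

The earlier runs and the new flask are simulated with constants of no real substance; the scatter is artificial.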